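**Assumptions (one line each)**
- Iridoid numbering is used: C1 is the acetal carbon, C3=C4 the enol ether, C5/C9 the ring-fusion carbons, C6–C8 the other cyclopentene carbons, C10 the CH2O on C8, and C11 the CH2O on C4.
- Genipin is taken as the natural (1R,4aS,7aS) β-lactol with H5 and H9 cis.
- Acylation of the C1 lactol is assumed to give the natural 1β-acyloxy anomer (cis to H9) as the major, chromatographically separable isomer.

## Retrosynthetic overview
1. Target **8** comes from photochemical dehydrogenative desaturation (C5–H/C6–H, forming the C5=C6 π-bond) of trans-diol **7**, done last because the dienyl enol ether is acid- and oxidation-labile.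
2. **7** comes from acyloxy-assisted anti-hydrolysis of the 7β,8β-epoxide **6**. This inverts C8 and gives the 7β-OH/8α-OH trans pair.
3. **6** comes from genipin (**1**) by convex-face epoxidation of C7=C8, reduction of the C11 ester to CH2OAc, and acylation of C1-OH and C10-OH as isovalerates.
4. Both rings are already present in genipin, which supplies C1, C5 and C9. C7 and C8 are set by the epoxide face plus the inversion, and C5 is destroyed in the last step.

## Route

**Step 1**
Reactants: **1** genipin
Product: **2** genipin 1,10-bis(TBS) ether
Conditions: TBSCl (2.5 equiv), imidazole (5 equiv), DMF, 0 °C → rt, 12 h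
Reagents that add atoms: tert-butyldimethylsilyl chloride, CC(C)(C)[Si](C)(C)Cl
Why: Silylation of the lactol and primary OH (standard TBS protection) stops the aluminium lactolate from ring-opening to an aldehyde in the DIBAL step and makes the substrate soluble for epoxidation. No stereocentre is touched.

**Step 2**
Reactants: **2**
Product: **3** 7β,8β-epoxide of **2**
Conditions: mCPBA (1.5 equiv), NaHCO3, CH2Cl2, 0 °C → rt
Reagents that add atoms: m-chloroperbenzoic acid, OOC(=O)c1cccc(Cl)c1
Why: Prilezhaev epoxidation takes the trisubstituted C7=C8 alkene because the C3=C4 enol ether is deactivated by the conjugated C11 ester. The peracid approaches the convex face (the side bearing H5/H9), since the pyran ring covers the other face. This places both epoxide C–O bonds β, as in natural 7β,8β-epoxy iridoids.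

**Step 3**
Reactants: **3**
Product: **4** C11 acetate (4-acetoxymethyl) analogue of **3**
Conditions: (i) DIBAL-H (4 equiv), CH2Cl2, −78 → −30 °C, 3 h; (ii) in the same pot, Ac2O (10 equiv), pyridine, DMAP, 0 °C
Reagents that add atoms: acetic anhydride, CC(=O)OC(C)=O
Why: DIBAL reduces the vinylogous carbonate CO2Me to the allylic aluminium alkoxide, which is acetylated in situ (avoids ionisation of the vinylogous allylic alcohol). The TBS ethers and the epoxide survive at ≤ −30 °C. No stereocentre is involved.

**Step 4**
Reactants: **4**
Product: **5** 1,10-diol (C1 lactol, C10 primary OH) with 11-OAc and the 7β,8β-epoxide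
Conditions: TBAF (3 equiv)/AcOH (3 equiv), THF, 0 °C, 2 h
Reagents that add atoms: none
Why: Acetic-acid-buffered fluoride removes both silyl groups without opening the tertiary epoxide or cleaving the acetate (standard desilylation). The C1 lactol is free again and the anomers equilibrate.

**Step 5**
Reactants: **5**
Product: **6** 1,10-di-O-isovaleryl (3-methylbutanoyl) 11-acetate 7β,8β-epoxide
Conditions: isovaleryl chloride (2.5 equiv), pyridine, DMAP (cat.), CH2Cl2, 0 °C, 3 h
Reagents that add atoms: isovaleryl chloride, CC(C)CC(=O)Cl
Why: Schotten–Baumann-type acylation of the primary OH and the more acidic lactol OH installs both isovalerates. The anomeric effect and approach anti to C8 favour the natural 1β (1S) acylal, which is separated from any α-anomer.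

**Step 6**
Reactants: **6**; water
Product: **7** 7β,8α-diol (C5-H, C6-H2 still saturated)
Conditions: Sc(OTf)3 (5 mol%), 2,6-di-tert-butylpyridine (10 mol%), MeCN/H2O 40:1, 0 °C, 2 h; then Et3N (1 equiv), rt, 30 min
Reagents that add atoms: water, O
Why: Neighbouring-group-assisted anti-opening (Prévost-type acyloxonium pathway). The Lewis-acid-activated epoxide is attacked at tertiary C8 from the α face by the C10 isovalerate carbonyl oxygen (5-exo, a 1,3-dioxolan-2-ylium). This inverts C8 so that OH is α and C10 is β, while C7–O stays β (the C7–O bond is never broken). Water then collapses the acyloxonium, and Et3N equilibrates any tertiary ester to the primary C10 ester. This sets the C7/C8 trans-diol of the target.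

**Step 7**
Reactants: **7**
Product: **8** target
Conditions: [Mes-Acr-Me]+BF4− (3 mol%), Co(dmgH)2PyCl (8 mol%), 2,6-lutidine (0.3 equiv), MeCN (0.02 M), 456 nm blue LEDs, N2, 25 °C, 6 h (H2 released)
Reagents that add atoms: none
Why: Proposed new method: excited acridinium (E*red ≈ +2.0 V) oxidises the C3=C4 enol ether to its radical cation, which strongly acidifies the allylic, tertiary C5–H. Lutidine removes this proton to give the C5/C3 allyl radical (stabilised by O2). Co(II) abstracts a β-H• from the less hindered C6-H2 (Hofmann-type selectivity over tertiary C9–H), forming the C5=C6 π-bond, and the Co(III)–H releases H2. The closest known reaction is acridinium/cobaloxime dehydrogenative desaturation, here extended to a polyoxygenated dihydropyran enol ether to make the conjugated dienyl enol ether. The C5 stereocentre is destroyed, and the C1, C7, C8 and C9 centres and the free secondary alcohol are untouched.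

## Compound list
1 | genipin, methyl (1R,4aS,7aS)-1-hydroxy-7-(hydroxymethyl)-1,4a,5,7a-tetrahydrocyclopenta[c]pyran-4-carboxylate | COC(=O)C1=CO[C@@H](O)[C@H]2[C@@H]1CC=C2CO | starting material
2 | genipin 1,10-bis(TBS) ether | COC(=O)C1=CO[C@@H](O[Si](C)(C)C(C)(C)C)[C@H]2[C@@H]1CC=C2CO[Si](C)(C)C(C)(C)C | intermediate
3 | 7β,8β-epoxide of 2 | COC(=O)C1=CO[C@@H](O[Si](C)(C)C(C)(C)C)[C@H]2[C@@H]1C[C@@H]3O[C@@]32CO[Si](C)(C)C(C)(C)C | intermediate
4 | 11-acetoxy (C11 CH2OAc) analogue of 3 | CC(=O)OCC1=CO[C@@H](O[Si](C)(C)C(C)(C)C)[C@H]2[C@@H]1C[C@@H]3O[C@@]32CO[Si](C)(C)C(C)(C)C | intermediate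
5 | 1-hydroxy (lactol), 10-hydroxy 11-acetate 7β,8β-epoxide | CC(=O)OCC1=CO[C@@H](O)[C@H]2[C@@H]1C[C@@H]3O[C@@]32CO | intermediate
6 | 1,10-di-O-isovaleryl 11-acetate 7β,8β-epoxide | CC(=O)OCC1=CO[C@@H](OC(=O)CC(C)C)[C@H]2[C@@H]1C[C@@H]3O[C@@]32COC(=O)CC(C)C | intermediate
7 | 7β,8α-dihydroxy 5,6-dihydro precursor of the target | CC(=O)OCC1=CO[C@@H](OC(=O)CC(C)C)[C@H]2[C@@H]1C[C@H](O)[C@]2(O)COC(=O)CC(C)C | intermediate
8 | target | CC(=O)OCC1=CO[C@@H](OC(=O)CC(C)C)[C@H]2C1=C[C@H](O)[C@]2(O)COC(=O)CC(C)C | target

**Total steps: 7. Longest linear sequence: 7.**

## Three steps most likely to fail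
1. **Step 7 (new photochemical desaturation).** The product dienyl enol ether is more oxidisable than the substrate, so over-oxidation is possible, and C9–H loss could give the C5=C9 isomer.
   Fallback (known chemistry): protect the diol of **7** as its bis-TES ether. Dehydrogenate by polar hydride abstraction/deprotonation with DDQ and 2,6-di-tert-butyl-4-methylpyridine in benzene, then remove the silyl groups with buffered TBAF/AcOH.
2. **Step 6 (acyloxy-assisted epoxide hydrolysis).** The enol ether and acylal are acid-labile, and attack at C7 instead of C8 would give the wrong diol.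
   Fallback: carry out the anti-opening at an acid-robust, ester-stage intermediate with a C10 acetate, where the C11 ester deactivates the enol ether. Then reduce all esters exhaustively (C1 kept as its TBS lactol ether), acetylate the less hindered C11-OH selectively, isovalerylate C10, and finally convert the C1 silyl lactol to the acylal.
3. **Step 3 (DIBAL reduction of the vinylogous ester next to the epoxide).** Over-reduction, deoxygenation through the vinylogous oxocarbenium, or epoxide opening are possible.
   Fallback: reorder so the reduction is done before epoxidation (**2** → DIBAL/Ac2O → desilylation). Then epoxidise the freed C10 allylic alcohol with VO(acac)2/TBHP, which is chemoselective for C7=C8 over the enol ether, and continue with acylation.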